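**Remark (one line):** chroman = 3,4-dihydro-2H-chromene (O-1, C-2, C-3, C-4, C-4a, C-5 to C-8, C-8a); the quinone is numbered with carbonyls at C-1 and C-4, methoxy groups at C-2, C-3 and C-5 and the chromanyl group at C-6; the target stereocenter is read as (3S); the centers drawn without configuration in 14, 18 and 20 and the E/Z mixture 13 are uncontrolled and are erased before the target.

## Retrosynthetic overview

1. The quinone ring is made last: target 22 ⇐ hydroquinone 21 (Ag2O) ⇐ 6π electrocyclization of dienylketene 19, which joins carbonyl carbon C-4 to methoxy-bearing C-5 ⇐ thermal 4π opening of 4-alkenyl-4-hydroxycyclobutenone 18.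
2. Enabling feature: quinone atoms C-1(=O), C-2(OMe), C-3(OMe), C-4(=O) with their four oxygens are dimethyl squarate 16; C-6 (bearing chroman C-3) and C-5 (OMe) are a 2-methoxyvinyl unit, and the para-dioxygen pattern maps onto the carbinol carbon and the ketene carbon.
3. 18 ⇐ squarate 16 + cis-β-methoxyvinyllithium 17 ⇐ (Z)-β-bromo enol ether 15 ⇐ enol ether 13 ⇐ acetal 12.
4. Pyran ring of the chroman: O-1/C-8a bond by intramolecular Pd aryl etherification of bromo alcohol 11; C-3 stereocenter by Evans alkylation of imide 8 with benzyl bromide 3.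
5. Ring order: chroman benzene ring purchased (in 1), pyran ring (step 7), four-membered ring purchased (16), quinone ring (step 11).

Key step: step 11

## Route

Step 1
Reactants: 1 3,4,5-trimethoxybenzyl alcohol
Product: 2 2-bromo-3,4,5-trimethoxybenzyl alcohol
Conditions: NBS, MeCN, 0 °C to rt
Reagents that add atoms: N-bromosuccinimide, O=C1CCC(=O)N1Br
Why: Electrophilic aromatic bromination; the two free ring positions are equivalent and each is ortho and para to a methoxy group, so monobromination next to the CH2OH group should result.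

Step 2
Reactants: 2 2-bromo-3,4,5-trimethoxybenzyl alcohol
Product: 3 2-bromo-3,4,5-trimethoxybenzyl bromide
Conditions: PBr3, CH2Cl2, 0 °C
Reagents that add atoms: phosphorus tribromide, BrP(Br)Br
Why: Conversion of a primary benzylic alcohol into the bromide by displacement on its phosphite ester; the aryl bromide and the methyl ethers are inert.

Step 3
Reactants: 4 methyl 4,4-dimethoxybutanoate
Product: 5 lithium 4,4-dimethoxybutanoate
Conditions: LiOH·H2O (1.0 equiv), THF/H2O, rt; evaporation, toluene azeotrope
Reagents that add atoms: lithium hydroxide, [Li+].[OH-]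
Why: Ester saponification; isolating the dry lithium salt avoids the free acid and any acidic work-up that would endanger the dimethyl acetal.

Step 4
Reactants: 5 lithium 4,4-dimethoxybutanoate; 6 (S)-4-benzyl-1,3-oxazolidin-2-one
Product: 8 (S)-4-benzyl-3-(4,4-dimethoxybutanoyl)-1,3-oxazolidin-2-one, via mixed pivalic anhydride 7 (not isolated)
Conditions: t-BuCOCl, THF, 0 °C; then 6, LiCl, Et3N, rt
Reagents that add atoms: none
Why: N-acylation of the oxazolidinone through the mixed pivalic anhydride, the nitrogen attacking the less hindered, non-pivaloyl carbonyl.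

Step 5
Reactants: 8 (S)-4-benzyl-3-(4,4-dimethoxybutanoyl)-1,3-oxazolidin-2-one; 3 2-bromo-3,4,5-trimethoxybenzyl bromide
Product: 10 (S)-4-benzyl-3-[(S)-2-(2-bromo-3,4,5-trimethoxybenzyl)-4,4-dimethoxybutanoyl]-1,3-oxazolidin-2-one, via sodium enolate 9 (not isolated)
Conditions: NaN(SiMe3)2, THF, −78 °C; then 3, −78 to −40 °C
Reagents that add atoms: none
Why: Evans asymmetric alkylation; the chelated sodium (Z)-enolate is attacked by the benzylic bromide on the face opposite the C-4 benzyl group of the auxiliary, which sets the future chroman C-3 center as (S).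

Step 6
Reactants: 10 (S)-4-benzyl-3-[(S)-2-(2-bromo-3,4,5-trimethoxybenzyl)-4,4-dimethoxybutanoyl]-1,3-oxazolidin-2-one
Product: 11 (S)-2-(2-bromo-3,4,5-trimethoxybenzyl)-4,4-dimethoxybutan-1-ol
Conditions: LiBH4, MeOH (1 equiv), THF, 0 °C
Reagents that add atoms: none

Why: Reductive cleavage of the N-acyl oxazolidinone by hydride attack at the exocyclic carbonyl; the α-center is not epimerized, and the aryl bromide and acetal are untouched.

Step 7
Reactants: 11 (S)-2-(2-bromo-3,4,5-trimethoxybenzyl)-4,4-dimethoxybutan-1-ol
Product: 12 (S)-3-(2,2-dimethoxyethyl)-6,7,8-trimethoxychroman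
Conditions: Pd(OAc)2 (cat.), 2-(di-tert-butylphosphino)-1,1'-binaphthyl (cat.), Cs2CO3, toluene, 80 °C
Reagents that add atoms: none
Why: Intramolecular Buchwald–Hartwig etherification; zerovalent palladium formed in situ inserts into the aryl C–Br bond and the bulky electron-rich phosphine favors C–O reductive elimination over β-hydride elimination, closing the six-membered pyran ring without touching the stereocenter.

Step 8
Reactants: 12 (S)-3-(2,2-dimethoxyethyl)-6,7,8-trimethoxychroman
Product: 13 (S)-6,7,8-trimethoxy-3-(2-methoxyvinyl)chroman (E/Z mixture)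
Conditions: Me3SiOTf, iPr2NEt, CH2Cl2, −20 °C to rt
Reagents that add atoms: none
Why: Silyl-triflate-mediated elimination of methanol from a dimethyl acetal through the oxocarbenium ion, which the amine deprotonates at the adjacent CH2; the alkene geometry is irrelevant for the next step.

Step 9
Reactants: 13 (S)-6,7,8-trimethoxy-3-(2-methoxyvinyl)chroman (E/Z mixture)
Product: 15 (R)-3-[(Z)-1-bromo-2-methoxyvinyl]-6,7,8-trimethoxychroman, via dibromo ether 14 (not isolated)
Conditions: Br2 (1.0 equiv), CH2Cl2, −78 °C; then Et3N, −78 °C to rt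
Reagents that add atoms: bromine, BrBr
Why: Bromination–dehydrobromination of an enol ether; bromine should add to the enol ether far faster than to the arene at −78 °C, and ionization of the α-bromo ether followed by loss of the H–C(Br) proton should give the β-bromo enol ether, mainly with Br cis to OMe as in the parent 2-bromovinyl ethers (the descriptor at C-3 changes to R only because of CIP priorities).

Step 10
Reactants: 15 (R)-3-[(Z)-1-bromo-2-methoxyvinyl]-6,7,8-trimethoxychroman; 16 dimethyl squarate (3,4-dimethoxycyclobut-3-ene-1,2-dione)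
Product: 18 4-hydroxy-2,3-dimethoxy-4-{(Z)-2-methoxy-1-[(3S)-6,7,8-trimethoxychroman-3-yl]vinyl}cyclobut-2-en-1-one, via vinyllithium 17 (not isolated)
Conditions: t-BuLi (2.0 equiv), THF, −78 °C; cannulation into 16, THF, −78 °C; aq NH4Cl; crude or Et3N-deactivated silica
Reagents that add atoms: none
Why: Bromine–lithium exchange with retention of alkene geometry gives the oxygen-chelated cis-β-methoxyvinyllithium, which does not eliminate LiOMe at −78 °C and adds 1,2 to one of the two equivalent squarate carbonyls; the new carbinol center is uncontrolled and is lost in step 11.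

Step 11
Reactants: 18 4-hydroxy-2,3-dimethoxy-4-{(Z)-2-methoxy-1-[(3S)-6,7,8-trimethoxychroman-3-yl]vinyl}cyclobut-2-en-1-one
Product: 22 (S)-2,3,5-trimethoxy-6-(6,7,8-trimethoxychroman-3-yl)-1,4-benzoquinone (target), via dienylketene 19 (not isolated), via cyclohexadienone 20 (not isolated), via hydroquinone 21 (not isolated)
Conditions: p-xylene, 138 °C, argon; cooling, then Ag2O, rt
Reagents that add atoms: none
Why: Heating opens the cyclobutenone by conrotatory 4π electrocyclic cleavage of its C-1/C-4 bond, the hydroxyl rotating outward and the methoxyvinyl group inward, to give (Z,Z)-dienylketene 19, whose ketene carbon and methoxy-bearing vinyl terminus join in a disrotatory 6π electrocyclization (six-membered ring) to cyclohexadienone 20; enolization gives hydroquinone 21 and Ag2O dehydrogenates it to the quinone. The closest known reaction type is the thermal ring expansion of 4-alkenyl-4-hydroxycyclobutenones derived from squarate esters to hydroquinones and quinones (Moore-type rearrangement). No stereocenter is created in the product: the carbinol center of 18 and C-6 of 20 become sp2, and chroman C-3 is a spectator under these neutral conditions. The selectivity needed is outward rotation of the donor hydroxyl group (torquoselectivity), which places the alkenyl group cis to the ketene so that ring closure outruns capture of the ketene by the hydroxyl; the positions of all six ring substituents are fixed by the connectivity of 18, since the ketene carbon can reach only the vinyl terminus. The methoxy group on that terminus points inward, which should be tolerated because the sp-hybridized ketene carbon carries no inward substituent. Ag2O should oxidize only the hydroquinone and leave the tetraalkoxy arene of the chroman untouched.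

## Compound list

1 | 3,4,5-trimethoxybenzyl alcohol | COc1cc(CO)cc(OC)c1OC | starting material
2 | 2-bromo-3,4,5-trimethoxybenzyl alcohol | COc1cc(CO)c(Br)c(OC)c1OC | intermediate
3 | 2-bromo-3,4,5-trimethoxybenzyl bromide | COc1cc(CBr)c(Br)c(OC)c1OC | intermediate
4 | methyl 4,4-dimethoxybutanoate | COC(OC)CCC(=O)OC | starting material
5 | lithium 4,4-dimethoxybutanoate | COC(OC)CCC(=O)[O-].[Li+] | intermediate
6 | (S)-4-benzyl-1,3-oxazolidin-2-one | O=C1N[C@@H](Cc2ccccc2)CO1 | starting material
7 | 4,4-dimethoxybutanoic pivalic anhydride | COC(OC)CCC(=O)OC(=O)C(C)(C)C | intermediate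
8 | (S)-4-benzyl-3-(4,4-dimethoxybutanoyl)-1,3-oxazolidin-2-one | COC(OC)CCC(=O)N1C(=O)OC[C@@H]1Cc1ccccc1 | intermediate
9 | sodium (Z)-enolate of 8 | COC(OC)C/C=C(\[O-])N1C(=O)OC[C@@H]1Cc1ccccc1.[Na+] | intermediate
10 | (S)-4-benzyl-3-[(S)-2-(2-bromo-3,4,5-trimethoxybenzyl)-4,4-dimethoxybutanoyl]-1,3-oxazolidin-2-one | COC(OC)C[C@H](Cc1cc(OC)c(OC)c(OC)c1Br)C(=O)N1C(=O)OC[C@@H]1Cc1ccccc1 | intermediate
11 | (S)-2-(2-bromo-3,4,5-trimethoxybenzyl)-4,4-dimethoxybutan-1-ol | COC(OC)C[C@H](Cc1cc(OC)c(OC)c(OC)c1Br)CO | intermediate
12 | (S)-3-(2,2-dimethoxyethyl)-6,7,8-trimethoxychroman | COC(OC)C[C@H]1COc2c(cc(OC)c(OC)c2OC)C1 | intermediate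
13 | (S)-6,7,8-trimethoxy-3-(2-methoxyvinyl)chroman (E/Z mixture) | COC=C[C@H]1COc2c(cc(OC)c(OC)c2OC)C1 | intermediate
14 | (3R)-3-(1,2-dibromo-2-methoxyethyl)-6,7,8-trimethoxychroman (diastereomer mixture) | COC(Br)C(Br)[C@H]1COc2c(cc(OC)c(OC)c2OC)C1 | intermediate
15 | (R)-3-[(Z)-1-bromo-2-methoxyvinyl]-6,7,8-trimethoxychroman | CO/C=C(\Br)[C@H]1COc2c(cc(OC)c(OC)c2OC)C1 | intermediate
16 | dimethyl squarate (3,4-dimethoxycyclobut-3-ene-1,2-dione) | COC1=C(OC)C(=O)C1=O | starting material
17 | 2-methoxy-1-[(3S)-6,7,8-trimethoxychroman-3-yl]vinyllithium (Li cis to OMe) | CO/C=C(\[Li])[C@H]1COc2c(cc(OC)c(OC)c2OC)C1 | intermediate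
18 | 4-hydroxy-2,3-dimethoxy-4-{(Z)-2-methoxy-1-[(3S)-6,7,8-trimethoxychroman-3-yl]vinyl}cyclobut-2-en-1-one (carbinol epimers) | CO/C=C(\C1(O)C(OC)=C(OC)C1=O)[C@H]1COc2c(cc(OC)c(OC)c2OC)C1 | intermediate
19 | (3Z,5Z)-4-hydroxy-2,3,6-trimethoxy-5-[(3S)-6,7,8-trimethoxychroman-3-yl]hexa-1,3,5-trien-1-one | O=C=C(OC)/C(OC)=C(/O)\C(=C/OC)[C@H]1COc2c(cc(OC)c(OC)c2OC)C1 | intermediate
20 | 4-hydroxy-2,3,6-trimethoxy-5-[(3S)-6,7,8-trimethoxychroman-3-yl]cyclohexa-2,4-dien-1-one (C-6 epimers) | COC1C(=O)C(OC)=C(OC)C(O)=C1[C@H]1COc2c(cc(OC)c(OC)c2OC)C1 | intermediate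
21 | 2,3,5-trimethoxy-6-[(3S)-6,7,8-trimethoxychroman-3-yl]benzene-1,4-diol | COc1c(O)c(OC)c(OC)c(O)c1[C@H]1COc2c(cc(OC)c(OC)c2OC)C1 | intermediate
22 | (S)-2,3,5-trimethoxy-6-(6,7,8-trimethoxychroman-3-yl)-1,4-benzoquinone | COC1=C(OC)C(=O)C([C@H]2COc3c(cc(OC)c(OC)c3OC)C2)=C(OC)C1=O | target

## Step count and risks

Total step count: 11. Longest linear sequence: 9 steps (steps 3 to 11, from 4); steps 1 and 2 form a two-step branch that joins at step 5.

Steps most likely to fail:

1. **Step 9.** Electrophilic bromination of the very electron-rich tetraoxygenated arene (chroman C-5) could compete with addition to the enol ether, and the dehydrobromination could give the wrong alkene geometry. Fallback, setting out from 13: iodo-methoxylation with N-iodosuccinimide in MeOH/CH2Cl2 at −40 °C, a milder halonium source that should spare the arene, would give (3R)-3-(1-iodo-2,2-dimethoxyethyl)-6,7,8-trimethoxychroman F1. Elimination of methanol with Me3SiOTf/iPr2NEt as in step 8 would give (R)-3-[(Z)-1-iodo-2-methoxyvinyl]-6,7,8-trimethoxychroman F2. Iodine–lithium exchange (t-BuLi, −78 °C) would then return to the route at vinyllithium 17, and hence at 18.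

2. **Step 7.** Oxidative addition at the di-ortho-substituted, electron-rich aryl bromide may be slow, and β-hydride elimination from the palladium alkoxide may oxidize the alcohol and hydrodebrominate the arene. Fallback, setting out from 11: the C–O bond to the arene is made first and the ring is closed at the primary carbon instead. Treatment with n-BuLi (2.2 equiv, THF, −78 °C; alkoxide formation, then bromine–lithium exchange), B(OMe)3 and then H2O2/NaOH would give (S)-2-(2-hydroxy-3,4,5-trimethoxybenzyl)-4,4-dimethoxybutan-1-ol F3. A Mitsunobu reaction (PPh3, diisopropyl azodicarboxylate, THF) would let the phenol oxygen displace the activated primary alcohol and return to the route at 12.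

3. **Step 11.** The free tertiary hydroxyl may capture the ketene (furanone formation), or the β-methoxyallylic carbinol may undergo allylic transposition on handling, in competition with the 6π closure. Fallback, setting out from 15 (with 16): lithiation and addition as in step 10, but with the lithium alkoxide silylated in the flask with Me3SiCl, would give 2,3-dimethoxy-4-{(Z)-2-methoxy-1-[(3S)-6,7,8-trimethoxychroman-3-yl]vinyl}-4-(trimethylsilyloxy)cyclobut-2-en-1-one F4. This can no longer add its oxygen to the ketene and is not prone to ionization. Thermolysis in p-xylene would give 2,3,6-trimethoxy-5-[(3S)-6,7,8-trimethoxychroman-3-yl]-4-(trimethylsilyloxy)phenol F5 by the same ring closure. Bu4NF in THF would then return to the route at hydroquinone 21, which Ag2O oxidizes to 22.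

## Further compounds

F1 | step 9 | (3R)-3-(1-iodo-2,2-dimethoxyethyl)-6,7,8-trimethoxychroman | COC(OC)C(I)[C@H]1COc2c(cc(OC)c(OC)c2OC)C1
F2 | step 9 | (R)-3-[(Z)-1-iodo-2-methoxyvinyl]-6,7,8-trimethoxychroman | CO/C=C(\I)[C@H]1COc2c(cc(OC)c(OC)c2OC)C1
F3 | step 7 | (S)-2-(2-hydroxy-3,4,5-trimethoxybenzyl)-4,4-dimethoxybutan-1-ol | COC(OC)C[C@H](Cc1cc(OC)c(OC)c(OC)c1O)CO
F4 | step 11 | 2,3-dimethoxy-4-{(Z)-2-methoxy-1-[(3S)-6,7,8-trimethoxychroman-3-yl]vinyl}-4-(trimethylsilyloxy)cyclobut-2-en-1-one | CO/C=C(\C1(O[Si](C)(C)C)C(OC)=C(OC)C1=O)[C@H]1COc2c(cc(OC)c(OC)c2OC)C1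
F5 | step 11 | 2,3,6-trimethoxy-5-[(3S)-6,7,8-trimethoxychroman-3-yl]-4-(trimethylsilyloxy)phenol | COc1c(O)c(OC)c(OC)c(O[Si](C)(C)C)c1[C@H]1COc2c(cc(OC)c(OC)c2OC)C1
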